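Both dihydrobenzofurans share one feature: the ring-fusion carbon C3a sits between two oxygen-bearing aryl carbons (C7a, carrying O1, and C4, carrying OH), a hidden 2-diazo-1,3-dioxygenated unit. Each furan ring is therefore cut at O1–C2 and C3a–C3 into an E-stilbene and an ortho-quinone diazide. In the key step the non-aromatic diazo dienone 17 meets the stilbene of dimer 13 under a chiral dirhodium carboxylate. Carbene transfer gives a spirocyclopropyl dienone, whose strain-releasing, rearomatising ring expansion forms C3a–C3 and O1–C2 in one operation, with C2 and C3 trans. The same operation (step 5) builds the other dihydrobenzofuran; two Heck reactions install the stilbenes and fluoride frees nine phenols.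

Key step: step 11

Abbreviations: TBSO = tert-butyldimethylsilyloxy; TIPSO = triisopropylsilyloxy; DBF2-yl = (2S,3S)-2-[2,4-bis(TBSO)phenyl]-3-[3,5-bis(TBSO)phenyl]-4-(TIPSO)-2,3-dihydrobenzofuran-7-yl; Rh2(TCPTTL)4 = dirhodium tetrakis[N-tetrachlorophthaloyl-tert-leucinate].

Remark on the chemistry: the enantiomer of Rh2(TCPTTL)4 is chosen to expose the alkene face that leads to the (3S) centre in steps 5 and 11. Its sense of induction cannot be predicted with confidence, so it is checked once on stilbene 2; the same enantiomer is used in both steps.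

Step 1
Reactants: 1 oxyresveratrol
Product: 2 (E)-2,3',4,5'-tetrakis(TBSO)stilbene
Conditions: TBSCl (5 equiv), imidazole, DMF, rt
Reagents that add atoms: tert-butyldimethylsilyl chloride, CC(C)(C)[Si](C)(C)Cl
Why: Silyl ether formation on all four phenols removes every O–H that a carbene could insert into and keeps the 2,4-dioxygenated ring a strong donor.

Step 2
Reactants: 3 2-nitroresorcinol
Product: 4 4-bromo-2-nitrobenzene-1,3-diol
Conditions: NBS (1.0 equiv), MeCN, 0 °C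
Reagents that add atoms: N-bromosuccinimide, O=C1CCC(=O)N1Br
Why: Electrophilic aromatic bromination goes ortho/para to the two OH groups (C4 and C6 are equivalent) and should stop at the monobromide with one equivalent of reagent.

Step 3
Reactants: 4 4-bromo-2-nitrobenzene-1,3-diol
Product: 5 2-amino-4-bromobenzene-1,3-diol
Conditions: H2 (1 atm), 5% Pt/C (sulfided), EtOAc, rt; used at once under argon
Reagents that add atoms: none
Why: Catalytic hydrogenation of a nitroarene over sulfided platinum should spare the aryl bromide.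

Step 4
Reactants: 5 2-amino-4-bromobenzene-1,3-diol
Product: 7 2-bromo-6-diazo-5-(TIPSO)cyclohexa-2,4-dien-1-one (quinone diazide A), via hydroxy quinone diazide 6 (not isolated)
Conditions: t-BuONO, AcOH (cat.), THF, 0 °C, dark; evaporate; then TIPSOTf (1.05 equiv), 2,6-lutidine, CH2Cl2, −40 °C
Reagents that add atoms: tert-butyl nitrite, CC(C)(C)ON=O; triisopropylsilyl triflate, CC(C)[Si](OS(=O)(=O)C(F)(F)F)(C(C)C)C(C)C
Why: Diazotisation of an ortho-aminophenol gives the ortho-quinone diazide directly, and O-silylation of the ambident 2-diazonioresorcinolate should occur at the oxygen remote from bromine, which is both less hindered and more basic.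

Step 5
Reactants: 2 (E)-2,3',4,5'-tetrakis(TBSO)stilbene; 7 quinone diazide A
Product: 9 (2S,3S)-7-bromo-2-[2,4-bis(TBSO)phenyl]-3-[3,5-bis(TBSO)phenyl]-4-(TIPSO)-2,3-dihydrobenzofuran, via spirocyclopropyl dienone 8 (not isolated)
Conditions: Rh2(TCPTTL)4 (2 mol %, the enantiomer that gives (2S,3S)-9), 4 Å MS, PhCF3, 40 °C, dark, slow addition of 7 (1.5 equiv)
Reagents that add atoms: none
Why: Proposed new method: a catalyst-controlled enantioselective formal [3+2] annulation of an ortho-quinone diazide with an E-stilbene, in which the rhodium carbene at the diazo carbon is attacked by the alkene carbon bearing the 3,5-disilyloxyphenyl group (charge builds on the carbon carrying the ortho,para-disilyloxyphenyl ring), the spirocyclopropane 8 opens to a phenoxide/benzylic cation pair and recloses through oxygen, the carboxylate pocket choosing the alkene face and so C3 (S) while C2 (S) follows from trans closure; the closest known reactions are the dirhodium-carboxylate-catalysed cyclopropanation and formal [3+2] annulation of quinone diazides and 2-diazo-1,3-diones with styrenes and enol ethers (Cloke–Wilson-type ring expansion).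

Step 6
Reactants: 10 3,5-dihydroxybenzaldehyde
Product: 11 3,5-bis(TBSO)benzaldehyde
Conditions: TBSCl (2.5 equiv), imidazole, DMF, rt
Reagents that add atoms: tert-butyldimethylsilyl chloride, CC(C)(C)[Si](C)(C)Cl
Why: Routine silyl ether formation on both phenols.

Step 7
Reactants: 11 3,5-bis(TBSO)benzaldehyde
Product: 12 3,5-bis(TBSO)styrene
Conditions: Ph3PCH3Br, n-BuLi, THF, 0 °C; then 11, 0 °C to rt
Reagents that add atoms: methyltriphenylphosphonium bromide, C[P+](c1ccccc1)(c1ccccc1)c1ccccc1.[Br-]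
Why: Wittig methylenation, with the ylide made by a lithium base so that no alkoxide is present to cleave the aryl silyl ethers.

Step 8
Reactants: 9 bromide of dihydrobenzofuran 2; 12 3,5-bis(TBSO)styrene
Product: 13 (2S,3S)-2-[2,4-bis(TBSO)phenyl]-3-[3,5-bis(TBSO)phenyl]-7-[(E)-2-[3,5-bis(TBSO)phenyl]ethenyl]-4-(TIPSO)-2,3-dihydrobenzofuran (dimer stilbene)
Conditions: Pd(P(t-Bu)3)2 (5 mol %), Cy2NMe, dioxane, 80 °C
Reagents that add atoms: none
Why: A Mizoroki–Heck reaction of the electron-rich aryl bromide should give the E-stilbene by syn insertion and syn β-hydride elimination, the amine base leaving silyl ethers and the benzylic stereocentres untouched.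

Step 9
Reactants: 14 4-bromo-2,6-dimethoxyaniline
Product: 15 2-amino-5-bromobenzene-1,3-diol
Conditions: BBr3 (4 equiv), CH2Cl2, −78 °C to rt; then H2O, NaHCO3 to pH 7; used at once under argon
Reagents that add atoms: none
Why: Lewis-acid cleavage of both equivalent aryl methyl ethers (BBr3 demethylation) should leave the C–Br bond alone.

Step 10
Reactants: 15 2-amino-5-bromobenzene-1,3-diol
Product: 17 3-bromo-6-diazo-5-(TIPSO)cyclohexa-2,4-dien-1-one (quinone diazide B), via hydroxy quinone diazide 16 (not isolated)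
Conditions: t-BuONO, AcOH (cat.), THF, 0 °C, dark; evaporate; then TIPSOTf (1.05 equiv), 2,6-lutidine, CH2Cl2, −40 °C
Reagents that add atoms: tert-butyl nitrite, CC(C)(C)ON=O; triisopropylsilyl triflate, CC(C)[Si](OS(=O)(=O)C(F)(F)F)(C(C)C)C(C)C
Why: Diazotisation of the ortho-aminophenol followed by O-silylation, as in step 4; the two oxygens are equivalent here, so only one silyl ether can form.

Step 11
Reactants: 13 dimer stilbene; 17 quinone diazide B
Product: 19 (2S,3S)-6-bromo-3-[3,5-bis(TBSO)phenyl]-2-(DBF2-yl)-4-(TIPSO)-2,3-dihydrobenzofuran, via spirocyclopropyl dienone 18 (not isolated)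
Conditions: Rh2(TCPTTL)4 (2 mol %, the enantiomer that gives the new (3S) centre of 19), 4 Å MS, PhCF3, 40 °C, dark, slow addition of 17 (1.5 equiv)
Reagents that add atoms: none
Why: Proposed new method: Rh2(TCPTTL)4 expels N2 from 17 to give an electrophilic rhodium carbene at the carbon that becomes C3a, and the alkene of 13 attacks it through the carbon bearing the 3,5-disilyloxyphenyl group (charge developing on the carbon that carries the ortho-alkoxy/para-silyloxy aryl ring), giving spirocyclopropyl dienone 18 with C3a–C3 in place. Heterolysis of the other cyclopropane bond to a phenoxide/benzylic cation pair and collapse of the phenoxide oxygen onto that cation forms O1–C2, driven by release of cyclopropane strain and rearomatisation of the six-membered ring. The closest known reactions are the dirhodium-carboxylate-catalysed cyclopropanation and formal [3+2] annulation of quinone diazides and of 2-diazo-1,3-diones with styrenes and enol ethers (Cloke–Wilson-type ring expansion), which to my knowledge have not been run with strong catalyst control or on 1,2-diarylethenes. The cyclopropane closes by [2+1] carbene transfer, and the dihydrofuran closes by a 1,3-shift that ends in a 5-exo-trig attack of O1 on the quinone-methide-like C2. C3 (S) is fixed by the alkene face that the chiral carboxylate pocket exposes to the carbene and is not touched again, while C2 (S) follows from closure anti to the C3 aryl group, reversible ionisation at the para-oxygenated benzylic C2 funnelling material to the trans isomer. The step needs chemoselectivity for the single alkene over the silyloxyarene rings (secured by the higher nucleophilicity of the stilbene and the bulk of the silyl groups), regioselectivity (secured by the unequal cation-stabilising power of the two aryl groups) and catalyst-dominated facial selectivity (the resident stereocentres C2' and C3' lie five bonds from the alkene).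

Step 12
Reactants: 19 bromide of the protected trimer; 20 4-(TBSO)styrene
Product: 21 (2S,3S)-3-[3,5-bis(TBSO)phenyl]-2-(DBF2-yl)-6-[(E)-2-[4-(TBSO)phenyl]ethenyl]-4-(TIPSO)-2,3-dihydrobenzofuran (nona-O-silyl gnetumontanin B)
Conditions: Pd(P(t-Bu)3)2 (5 mol %), Cy2NMe, dioxane, 80 °C
Reagents that add atoms: none
Why: A second Mizoroki–Heck reaction at the unhindered C6 bromide should give the E-4-silyloxystyryl group, there being no other alkene or halide in 19.

Step 13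
Reactants: 21 nona-O-silyl gnetumontanin B
Product: 22 gnetumontanin B
Conditions: Bu4NF (12 equiv), AcOH (12 equiv), THF, 0 °C to rt, argon
Reagents that add atoms: none
Why: Fluoride-mediated cleavage of all nine aryl silyl ethers, buffered with acetic acid so that no free phenoxide opens or epimerises the dihydrobenzofurans or oxidises in air; no stereocentre is touched.

Compound list

1 | oxyresveratrol, (E)-4-[2-(3,5-dihydroxyphenyl)ethenyl]benzene-1,3-diol | Oc1ccc(/C=C/c2cc(O)cc(O)c2)c(O)c1 | starting material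
2 | (E)-2,3',4,5'-tetrakis(TBSO)stilbene | CC(C)(C)[Si](C)(C)Oc1ccc(/C=C/c2cc(O[Si](C)(C)C(C)(C)C)cc(O[Si](C)(C)C(C)(C)C)c2)c(O[Si](C)(C)C(C)(C)C)c1 | intermediate
3 | 2-nitroresorcinol (2-nitrobenzene-1,3-diol) | Oc1cccc(O)c1[N+](=O)[O-] | starting material
4 | 4-bromo-2-nitrobenzene-1,3-diol | Oc1ccc(Br)c(O)c1[N+](=O)[O-] | intermediate
5 | 2-amino-4-bromobenzene-1,3-diol | Nc1c(O)ccc(Br)c1O | intermediate
6 | 2-bromo-6-diazo-5-hydroxycyclohexa-2,4-dien-1-one (hydroxy quinone diazide) | O=C1C(Br)=CC=C(O)C1=[N+]=[N-] | intermediate (not isolated)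
7 | 2-bromo-6-diazo-5-(TIPSO)cyclohexa-2,4-dien-1-one (quinone diazide A) | O=C1C(Br)=CC=C(O[Si](C(C)C)(C(C)C)C(C)C)C1=[N+]=[N-] | intermediate
8 | (1S,2S)-1-[2,4-bis(TBSO)phenyl]-2-[3,5-bis(TBSO)phenyl]-5-bromo-8-(TIPSO)spiro[2.5]octa-5,7-dien-4-one, aryl groups trans, spiro centre either way | CC(C)(C)[Si](C)(C)Oc1ccc([C@@H]2[C@@H](c3cc(O[Si](C)(C)C(C)(C)C)cc(O[Si](C)(C)C(C)(C)C)c3)C23C(=O)C(Br)=CC=C3O[Si](C(C)C)(C(C)C)C(C)C)c(O[Si](C)(C)C(C)(C)C)c1 | intermediate (not isolated)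
9 | (2S,3S)-7-bromo-2-[2,4-bis(TBSO)phenyl]-3-[3,5-bis(TBSO)phenyl]-4-(TIPSO)-2,3-dihydrobenzofuran | Brc1ccc(O[Si](C(C)C)(C(C)C)C(C)C)c2c1O[C@H](c1ccc(O[Si](C)(C)C(C)(C)C)cc1O[Si](C)(C)C(C)(C)C)[C@H]2c1cc(O[Si](C)(C)C(C)(C)C)cc(O[Si](C)(C)C(C)(C)C)c1 | intermediate
10 | 3,5-dihydroxybenzaldehyde | O=Cc1cc(O)cc(O)c1 | starting material
11 | 3,5-bis(TBSO)benzaldehyde | O=Cc1cc(O[Si](C)(C)C(C)(C)C)cc(O[Si](C)(C)C(C)(C)C)c1 | intermediate
12 | 3,5-bis(TBSO)styrene | C=Cc1cc(O[Si](C)(C)C(C)(C)C)cc(O[Si](C)(C)C(C)(C)C)c1 | intermediate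
13 | (2S,3S)-2-[2,4-bis(TBSO)phenyl]-3-[3,5-bis(TBSO)phenyl]-7-[(E)-2-[3,5-bis(TBSO)phenyl]ethenyl]-4-(TIPSO)-2,3-dihydrobenzofuran (dimer stilbene) | CC(C)(C)[Si](C)(C)Oc1cc(/C=C/c2ccc(O[Si](C(C)C)(C(C)C)C(C)C)c3c2O[C@H](c2ccc(O[Si](C)(C)C(C)(C)C)cc2O[Si](C)(C)C(C)(C)C)[C@H]3c2cc(O[Si](C)(C)C(C)(C)C)cc(O[Si](C)(C)C(C)(C)C)c2)cc(O[Si](C)(C)C(C)(C)C)c1 | intermediate
14 | 4-bromo-2,6-dimethoxyaniline | COc1cc(Br)cc(OC)c1N | starting material
15 | 2-amino-5-bromobenzene-1,3-diol | Nc1c(O)cc(Br)cc1O | intermediate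
16 | 3-bromo-6-diazo-5-hydroxycyclohexa-2,4-dien-1-one (hydroxy quinone diazide) | O=C1C=C(Br)C=C(O)C1=[N+]=[N-] | intermediate (not isolated)
17 | 3-bromo-6-diazo-5-(TIPSO)cyclohexa-2,4-dien-1-one (quinone diazide B) | O=C1C=C(Br)C=C(O[Si](C(C)C)(C(C)C)C(C)C)C1=[N+]=[N-] | intermediate
18 | (1S,2S)-6-bromo-1-(DBF2-yl)-2-[3,5-bis(TBSO)phenyl]-8-(TIPSO)spiro[2.5]octa-5,7-dien-4-one, aryl groups trans, spiro centre either way | c1([C@@H]2[C@@H](c3cc(O[Si](C)(C)C(C)(C)C)cc(O[Si](C)(C)C(C)(C)C)c3)C23C(=O)C=C(Br)C=C3O[Si](C(C)C)(C(C)C)C(C)C)ccc(O[Si](C(C)C)(C(C)C)C(C)C)c2c1O[C@H](c1ccc(O[Si](C)(C)C(C)(C)C)cc1O[Si](C)(C)C(C)(C)C)[C@H]2c1cc(O[Si](C)(C)C(C)(C)C)cc(O[Si](C)(C)C(C)(C)C)c1 | intermediate (not isolated)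
19 | (2S,3S)-6-bromo-3-[3,5-bis(TBSO)phenyl]-2-(DBF2-yl)-4-(TIPSO)-2,3-dihydrobenzofuran | Brc1cc(O[Si](C(C)C)(C(C)C)C(C)C)c2c(c1)O[C@H](c1ccc(O[Si](C(C)C)(C(C)C)C(C)C)c3c1O[C@H](c1ccc(O[Si](C)(C)C(C)(C)C)cc1O[Si](C)(C)C(C)(C)C)[C@H]3c1cc(O[Si](C)(C)C(C)(C)C)cc(O[Si](C)(C)C(C)(C)C)c1)[C@H]2c1cc(O[Si](C)(C)C(C)(C)C)cc(O[Si](C)(C)C(C)(C)C)c1 | intermediate
20 | 4-(TBSO)styrene | C=Cc1ccc(O[Si](C)(C)C(C)(C)C)cc1 | starting material
21 | (2S,3S)-3-[3,5-bis(TBSO)phenyl]-2-(DBF2-yl)-6-[(E)-2-[4-(TBSO)phenyl]ethenyl]-4-(TIPSO)-2,3-dihydrobenzofuran (nona-O-silyl gnetumontanin B) | CC(C)(C)[Si](C)(C)Oc1ccc(/C=C/c2cc(O[Si](C(C)C)(C(C)C)C(C)C)c3c(c2)O[C@H](c2ccc(O[Si](C(C)C)(C(C)C)C(C)C)c4c2O[C@H](c2ccc(O[Si](C)(C)C(C)(C)C)cc2O[Si](C)(C)C(C)(C)C)[C@H]4c2cc(O[Si](C)(C)C(C)(C)C)cc(O[Si](C)(C)C(C)(C)C)c2)[C@H]3c2cc(O[Si](C)(C)C(C)(C)C)cc(O[Si](C)(C)C(C)(C)C)c2)cc1 | intermediate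
22 | gnetumontanin B, (2S,3S,2'S,3'S), both dihydrobenzofurans trans | Oc1ccc(/C=C/c2cc(O)c3c(c2)O[C@H](c2ccc(O)c4c2O[C@H](c2ccc(O)cc2O)[C@H]4c2cc(O)cc(O)c2)[C@H]3c2cc(O)cc(O)c2)cc1 | target

Total step count: 13. Longest linear sequence: 8 steps (2, 3, 4, 5, 8, 11, 12, 13).

Steps most likely to fail

Step 11. The rhodium carbene may be consumed by ring contraction or by attack on the silyloxyarene rings before the hindered 1,2-diaryl alkene reacts, or the catalyst may fail to override the resident stereocentres so that both alkene faces react. The fallback uses known chemistry, sets out from 13 and comes back at 21. Compound 13 and commercial methyl 3,5-dioxocyclohexane-1-carboxylate are joined by the manganese-triacetate-mediated oxidative [3+2] annulation known for 1,3-diones and stilbenes (Mn(OAc)3·2H2O, Cu(OAc)2, AcOH/MeCN, 60 °C). This forms the same two bonds by a radical–polar crossover without diazo chemistry and should give the trans keto ester methyl (2S,3S)-3-[3,5-bis(TBSO)phenyl]-2-(DBF2-yl)-4-oxo-2,3,4,5,6,7-hexahydrobenzofuran-6-carboxylate F1. There is no facial control, so the ring diastereomers are separated by chromatography at this point; the C6 epimers are of no consequence. Dehydrogenation (IBX, 4-methoxypyridine N-oxide, DMSO, rt) gives the phenol ester methyl (2S,3S)-3-[3,5-bis(TBSO)phenyl]-2-(DBF2-yl)-4-hydroxy-2,3-dihydrobenzofuran-6-carboxylate F2. TIPSOTf/2,6-lutidine gives its silyl ether methyl (2S,3S)-3-[3,5-bis(TBSO)phenyl]-2-(DBF2-yl)-4-(TIPSO)-2,3-dihydrobenzofuran-6-carboxylate F3. Reduction with i-Bu2AlH (CH2Cl2, −78 °C) gives the benzylic alcohol [(2S,3S)-3-[3,5-bis(TBSO)phenyl]-2-(DBF2-yl)-4-(TIPSO)-2,3-dihydrobenzofuran-6-yl]methanol F4, and MnO2 gives the aldehyde (2S,3S)-3-[3,5-bis(TBSO)phenyl]-2-(DBF2-yl)-4-(TIPSO)-2,3-dihydrobenzofuran-6-carbaldehyde F5. Wittig methylenation (Ph3PCH3Br, n-BuLi, THF) gives the vinylarene (2S,3S)-3-[3,5-bis(TBSO)phenyl]-2-(DBF2-yl)-6-ethenyl-4-(TIPSO)-2,3-dihydrobenzofuran F6. A Heck reaction with commercial (4-bromophenoxy)(tert-butyl)dimethylsilane under the conditions of step 12 returns to 21.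

Step 5. Enantiofacial discrimination by the catalyst may be poor on the 1,2-diaryl alkene, or the carbene may be lost to side reactions. The fallback uses known chemistry, sets out from 2 and comes back at 9. Compound 2 and cyclohexane-1,3-dione undergo the same Mn(OAc)3-mediated oxidative [3+2] annulation to the racemic trans ketone 2-[2,4-bis(TBSO)phenyl]-3-[3,5-bis(TBSO)phenyl]-3,5,6,7-tetrahydrobenzofuran-4(2H)-one F7. IBX dehydrogenation gives the racemic phenol trans-2-[2,4-bis(TBSO)phenyl]-3-[3,5-bis(TBSO)phenyl]-2,3-dihydrobenzofuran-4-ol F8. NBS (MeCN, −20 °C) brominates para to the free OH, the most activated position, to give the racemic bromophenol trans-7-bromo-2-[2,4-bis(TBSO)phenyl]-3-[3,5-bis(TBSO)phenyl]-2,3-dihydrobenzofuran-4-ol F9. TIPSOTf/2,6-lutidine gives racemic 9, and 9 is obtained from it by preparative chromatography on a chiral stationary phase.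

Step 4. Silylation of the ambident anion may occur in part at the oxygen next to bromine, and the silylated quinone diazide may hydrolyse on handling. The fallback sets out from 3 and comes back at 7, fixing the regiochemistry in a C–Br bond-forming step instead. Compound 3 is monosilylated (TIPSCl 1.0 equiv, imidazole, DMF) to 2-nitro-3-(TIPSO)phenol F10. Ortho-selective bromination of the remaining phenol (NBS, i-Pr2NH cat., CH2Cl2, 0 °C; the position para to OH is shielded by the neighbouring TIPSO group) gives 6-bromo-2-nitro-3-(TIPSO)phenol F11. Hydrogenation over sulfided Pt/C gives 2-amino-6-bromo-3-(TIPSO)phenol F12, and t-BuONO (THF, 0 °C) then gives 7 directly.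

Further compounds

F1 | step 11 | methyl (2S,3S)-3-[3,5-bis(TBSO)phenyl]-2-(DBF2-yl)-4-oxo-2,3,4,5,6,7-hexahydrobenzofuran-6-carboxylate (C6 epimers) | COC(=O)C1CC(=O)C2=C(C1)O[C@H](c1ccc(O[Si](C(C)C)(C(C)C)C(C)C)c3c1O[C@H](c1ccc(O[Si](C)(C)C(C)(C)C)cc1O[Si](C)(C)C(C)(C)C)[C@H]3c1cc(O[Si](C)(C)C(C)(C)C)cc(O[Si](C)(C)C(C)(C)C)c1)[C@H]2c1cc(O[Si](C)(C)C(C)(C)C)cc(O[Si](C)(C)C(C)(C)C)c1
F2 | step 11 | methyl (2S,3S)-3-[3,5-bis(TBSO)phenyl]-2-(DBF2-yl)-4-hydroxy-2,3-dihydrobenzofuran-6-carboxylate | COC(=O)c1cc(O)c2c(c1)O[C@H](c1ccc(O[Si](C(C)C)(C(C)C)C(C)C)c3c1O[C@H](c1ccc(O[Si](C)(C)C(C)(C)C)cc1O[Si](C)(C)C(C)(C)C)[C@H]3c1cc(O[Si](C)(C)C(C)(C)C)cc(O[Si](C)(C)C(C)(C)C)c1)[C@H]2c1cc(O[Si](C)(C)C(C)(C)C)cc(O[Si](C)(C)C(C)(C)C)c1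
F3 | step 11 | methyl (2S,3S)-3-[3,5-bis(TBSO)phenyl]-2-(DBF2-yl)-4-(TIPSO)-2,3-dihydrobenzofuran-6-carboxylate | COC(=O)c1cc(O[Si](C(C)C)(C(C)C)C(C)C)c2c(c1)O[C@H](c1ccc(O[Si](C(C)C)(C(C)C)C(C)C)c3c1O[C@H](c1ccc(O[Si](C)(C)C(C)(C)C)cc1O[Si](C)(C)C(C)(C)C)[C@H]3c1cc(O[Si](C)(C)C(C)(C)C)cc(O[Si](C)(C)C(C)(C)C)c1)[C@H]2c1cc(O[Si](C)(C)C(C)(C)C)cc(O[Si](C)(C)C(C)(C)C)c1
F4 | step 11 | [(2S,3S)-3-[3,5-bis(TBSO)phenyl]-2-(DBF2-yl)-4-(TIPSO)-2,3-dihydrobenzofuran-6-yl]methanol | OCc1cc(O[Si](C(C)C)(C(C)C)C(C)C)c2c(c1)O[C@H](c1ccc(O[Si](C(C)C)(C(C)C)C(C)C)c3c1O[C@H](c1ccc(O[Si](C)(C)C(C)(C)C)cc1O[Si](C)(C)C(C)(C)C)[C@H]3c1cc(O[Si](C)(C)C(C)(C)C)cc(O[Si](C)(C)C(C)(C)C)c1)[C@H]2c1cc(O[Si](C)(C)C(C)(C)C)cc(O[Si](C)(C)C(C)(C)C)c1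
F5 | step 11 | (2S,3S)-3-[3,5-bis(TBSO)phenyl]-2-(DBF2-yl)-4-(TIPSO)-2,3-dihydrobenzofuran-6-carbaldehyde | O=Cc1cc(O[Si](C(C)C)(C(C)C)C(C)C)c2c(c1)O[C@H](c1ccc(O[Si](C(C)C)(C(C)C)C(C)C)c3c1O[C@H](c1ccc(O[Si](C)(C)C(C)(C)C)cc1O[Si](C)(C)C(C)(C)C)[C@H]3c1cc(O[Si](C)(C)C(C)(C)C)cc(O[Si](C)(C)C(C)(C)C)c1)[C@H]2c1cc(O[Si](C)(C)C(C)(C)C)cc(O[Si](C)(C)C(C)(C)C)c1
F6 | step 11 | (2S,3S)-3-[3,5-bis(TBSO)phenyl]-2-(DBF2-yl)-6-ethenyl-4-(TIPSO)-2,3-dihydrobenzofuran | C=Cc1cc(O[Si](C(C)C)(C(C)C)C(C)C)c2c(c1)O[C@H](c1ccc(O[Si](C(C)C)(C(C)C)C(C)C)c3c1O[C@H](c1ccc(O[Si](C)(C)C(C)(C)C)cc1O[Si](C)(C)C(C)(C)C)[C@H]3c1cc(O[Si](C)(C)C(C)(C)C)cc(O[Si](C)(C)C(C)(C)C)c1)[C@H]2c1cc(O[Si](C)(C)C(C)(C)C)cc(O[Si](C)(C)C(C)(C)C)c1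
F7 | step 5 | racemic trans-2-[2,4-bis(TBSO)phenyl]-3-[3,5-bis(TBSO)phenyl]-3,5,6,7-tetrahydrobenzofuran-4(2H)-one, (2S,3S) enantiomer drawn | C1CC(=O)C2=C(C1)O[C@H](c1ccc(O[Si](C)(C)C(C)(C)C)cc1O[Si](C)(C)C(C)(C)C)[C@H]2c1cc(O[Si](C)(C)C(C)(C)C)cc(O[Si](C)(C)C(C)(C)C)c1
F8 | step 5 | racemic trans-2-[2,4-bis(TBSO)phenyl]-3-[3,5-bis(TBSO)phenyl]-2,3-dihydrobenzofuran-4-ol, (2S,3S) enantiomer drawn | c1cc(O)c2c(c1)O[C@H](c1ccc(O[Si](C)(C)C(C)(C)C)cc1O[Si](C)(C)C(C)(C)C)[C@H]2c1cc(O[Si](C)(C)C(C)(C)C)cc(O[Si](C)(C)C(C)(C)C)c1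
F9 | step 5 | racemic trans-7-bromo-2-[2,4-bis(TBSO)phenyl]-3-[3,5-bis(TBSO)phenyl]-2,3-dihydrobenzofuran-4-ol, (2S,3S) enantiomer drawn | Brc1ccc(O)c2c1O[C@H](c1ccc(O[Si](C)(C)C(C)(C)C)cc1O[Si](C)(C)C(C)(C)C)[C@H]2c1cc(O[Si](C)(C)C(C)(C)C)cc(O[Si](C)(C)C(C)(C)C)c1
F10 | step 4 | 2-nitro-3-(TIPSO)phenol | Oc1cccc(O[Si](C(C)C)(C(C)C)C(C)C)c1[N+](=O)[O-]
F11 | step 4 | 6-bromo-2-nitro-3-(TIPSO)phenol | Oc1c(Br)ccc(O[Si](C(C)C)(C(C)C)C(C)C)c1[N+](=O)[O-]
F12 | step 4 | 2-amino-6-bromo-3-(TIPSO)phenol | Nc1c(O)c(Br)ccc1O[Si](C(C)C)(C(C)C)C(C)C
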